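**Retrosynthetic overview**
1. The target is a plagiochiline-type 2,3-secoaromadendrane; atom labels below use aromadendrane numbering (C-2 acetal, C-8 ketone, C-14 formyl, C-15 CH2OAc, C-11 CMe2; target = 1R,2S,5R,6R,7S).
2. Last bond C-8–C-9: a σ-acyl radical from a C-8 aldehyde adds 7-endo to a β-stannyl enal and expels Bu3Sn•, giving the enone–enal directly; the enal carbon C-14 comes from radical stannylformylation of a C-10 ethynyl group with CO.
3. Pyran: HCl addition to a 4H-pyran, then acetate displacement with inversion (sets C-1 and C-2); the 4H-pyran comes from Michael addition/cyclodehydration of malonaldehyde on a 2-ethynyl enal (sets C-5).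
4. The enal comes from a cis-cyclopropane acetal and (Z)-1-methoxybut-1-en-3-yne; the cyclopropane (C-6, C-7) from enantioselective carbomagnesiation of 3,3-dimethylcyclopropene.
5. Ring order: cyclopropane (step 1), pyran (steps 5–6), seven-membered ring (step 11).

Assumption: compounds 1, 8 and 11 are taken as purchasable, and the ligand named in step 1 is assumed to give the (1S,3R) product (its antipode is used otherwise).

**Route**

Step 1
Reactants: 1 3,3-dimethylcyclopropene; 2 vinylmagnesium bromide; 3 formaldehyde (as paraformaldehyde)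
Product: 4 [(1S,3R)-3-ethenyl-2,2-dimethylcyclopropyl]methanol
Conditions: CuI (5 mol%), (R)-DTBM-SEGPHOS (6 mol%), Et2O/PhMe, −30 °C; then (CH2O)n, −30 °C → rt; aq. NH4Cl
Reagents that add atoms: none
Why: Copper-catalysed enantioselective syn-carbomagnesiation of the strained alkene gives a configurationally stable cis-cyclopropylmagnesium species that is hydroxymethylated with retention, so C-6 and C-7 are set cis in one operation and their absolute sense is fixed by the ligand.

Step 2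
Reactants: 4 [(1S,3R)-3-ethenyl-2,2-dimethylcyclopropyl]methanol
Product: 5 tert-butyl{[(1S,3R)-3-ethenyl-2,2-dimethylcyclopropyl]methoxy}diphenylsilane
Conditions: TBDPSCl, imidazole, DMF, 0 °C → rt
Reagents that add atoms: tert-butyl(chloro)diphenylsilane, CC(C)(C)[Si](Cl)(c1ccccc1)c1ccccc1
Why: Routine silylation of a primary alcohol gives an ether that survives the later acid, amine and hydride steps and provides the bulk that shields one face of C-5 in step 5, with no stereocentre touched.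

Step 3
Reactants: 5 tert-butyl{[(1S,3R)-3-ethenyl-2,2-dimethylcyclopropyl]methoxy}diphenylsilane
Product: 7 tert-butyl{[(1S,3R)-3-(dimethoxymethyl)-2,2-dimethylcyclopropyl]methoxy}diphenylsilane, via aldehyde 6 (not isolated)
Conditions: O3, CH2Cl2/MeOH, −78 °C; Me2S, → rt; then HC(OMe)3, TsOH·H2O (cat.), rt
Reagents that add atoms: ozone, O=[O+][O-] (oxygen kept only in 6); trimethyl orthoformate, COC(OC)OC
Why: Ozonolysis with reductive work-up cleaves the vinyl group to the cis aldehyde without epimerisation and orthoformate acetalisation gives the acetal electrophile for step 4, no new stereocentre being formed.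

Step 4
Reactants: 7 tert-butyl{[(1S,3R)-3-(dimethoxymethyl)-2,2-dimethylcyclopropyl]methoxy}diphenylsilane; 8 (Z)-1-methoxybut-1-en-3-yne
Product: 10 (2E)-3-[(1R,3S)-3-({[tert-butyl(diphenyl)silyl]oxy}methyl)-2,2-dimethylcyclopropyl]-2-ethynylprop-2-enal, via trimethoxy adduct 9 (not isolated)
Conditions: BF3·OEt2 (10 mol%), CH2Cl2, −40 °C; then AcOH/H2O/NaOAc, 70 °C
Reagents that add atoms: water, O
Why: Lewis-acid enol ether–acetal condensation (Müller-Cunradi–Pieroh/Isler chain extension) joins the oxocarbenium ion of 7 to the nucleophilic C-2 of the enol ether, and buffered hydrolysis with loss of methanol gives the thermodynamically preferred (E)-2-ethynyl enal without creating a stereocentre.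

Step 5
Reactants: 10 (2E)-3-[(1R,3S)-3-({[tert-butyl(diphenyl)silyl]oxy}methyl)-2,2-dimethylcyclopropyl]-2-ethynylprop-2-enal; 11 sodium malonaldehyde (sodium (E)-3-oxoprop-1-en-1-olate)
Product: 13 (4R)-4-[(1R,3S)-3-({[tert-butyl(diphenyl)silyl]oxy}methyl)-2,2-dimethylcyclopropyl]-5-ethynyl-4H-pyran-3-carbaldehyde, via lactol 12 (not isolated)
Conditions: AcOH (1.2 equiv), pyrrolidine (20 mol%), MeCN, 0 °C → rt; then TsOH·H2O (10 mol%), 4 Å MS, PhMe, 40 °C
Reagents that add atoms: none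
Why: Amine-catalysed Michael addition of malonaldehyde, hemiacetal closure and acid-catalysed dehydration (Hantzsch-type 4H-pyran synthesis), in which the nucleophile attacks C-5 of the s-trans bisected vinylcyclopropane conformer from the face away from the bulky cis CH2OTBDPS group on C-7 and so sets 5R.

Step 6
Reactants: 13 (4R)-4-[(1R,3S)-3-({[tert-butyl(diphenyl)silyl]oxy}methyl)-2,2-dimethylcyclopropyl]-5-ethynyl-4H-pyran-3-carbaldehyde
Product: 15 (2S,3R,4R)-4-[(1R,3S)-3-({[tert-butyl(diphenyl)silyl]oxy}methyl)-2,2-dimethylcyclopropyl]-3-ethynyl-5-formyl-3,4-dihydro-2H-pyran-2-yl acetate, via anomeric chloride 14 (not isolated)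
Conditions: HCl (1.05 equiv, Et2O), CH2Cl2, −78 °C; then Bu4NOAc, −78 → −20 °C
Reagents that add atoms: hydrogen chloride, Cl (for 14); tetrabutylammonium acetate, CC(=O)[O-].CCCC[N+](CCCC)(CCCC)CCCC
Why: Markovnikov hydrochlorination of the more electron-rich enol ether (the other is a deactivated vinylogous formate) delivers the proton to C-1 anti to the pseudoaxial cyclopropyl group (H-1 cis to H-5) and gives the axial anomeric chloride, which acetate displaces with inversion (Koenigs–Knorr-type SN2) so that the acetoxy group ends cis to the C-1 and C-5 carbon substituents (2S).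

Step 7
Reactants: 15 (2S,3R,4R)-4-[(1R,3S)-3-({[tert-butyl(diphenyl)silyl]oxy}methyl)-2,2-dimethylcyclopropyl]-3-ethynyl-5-formyl-3,4-dihydro-2H-pyran-2-yl acetate
Product: 17 [(2S,3R,4R)-2-(acetyloxy)-4-[(1R,3S)-3-({[tert-butyl(diphenyl)silyl]oxy}methyl)-2,2-dimethylcyclopropyl]-3-ethynyl-3,4-dihydro-2H-pyran-5-yl]methyl acetate, via alcohol 16 (not isolated)
Conditions: NaBH4, CeCl3·7H2O, THF/MeOH, −40 °C; then pyridine, Ac2O, DMAP, 0 °C → rt (same flask)
Reagents that add atoms: acetic anhydride, CC(=O)OC(C)=O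
Why: Luche 1,2-reduction of the only aldehyde (a β-alkoxy acrolein) and in situ acetylation of the alkoxide install the C-15 acetate while the anomeric acetate, alkyne and silyl ether are untouched and no stereocentre changes.

Step 8
Reactants: 17 [(2S,3R,4R)-2-(acetyloxy)-4-[(1R,3S)-3-({[tert-butyl(diphenyl)silyl]oxy}methyl)-2,2-dimethylcyclopropyl]-3-ethynyl-3,4-dihydro-2H-pyran-5-yl]methyl acetate; 18 carbon monoxide
Product: 19 [(2S,3R,4R)-2-(acetyloxy)-4-[(1R,3S)-3-({[tert-butyl(diphenyl)silyl]oxy}methyl)-2,2-dimethylcyclopropyl]-3-[3-oxo-1-(tributylstannyl)prop-1-en-2-yl]-3,4-dihydro-2H-pyran-5-yl]methyl acetate (E/Z mixture)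
Conditions: Bu3SnH (1.2 equiv, slow addition), CO (80 atm), AIBN (cat.), PhH (0.02 M), 80 °C
Reagents that add atoms: tributylstannane, CCCC[SnH](CCCC)CCCC
Why: Proposed new method: Bu3Sn• adds to the terminal alkyne carbon C-9, the σ-vinyl radical at C-10 captures CO under pressure faster than it is reduced by the slowly fed stannane, and the resulting acyl radical takes H from Bu3SnH to give the β-stannyl enal with C-14 in place (radical stannylformylation, an addition in which nothing is lost), the closest known reactions being radical thioformylation of terminal alkynes with thiols and CO and tin-hydride/CO formylation of alkyl halides.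

Step 9
Reactants: 19 [(2S,3R,4R)-2-(acetyloxy)-4-[(1R,3S)-3-({[tert-butyl(diphenyl)silyl]oxy}methyl)-2,2-dimethylcyclopropyl]-3-[3-oxo-1-(tributylstannyl)prop-1-en-2-yl]-3,4-dihydro-2H-pyran-5-yl]methyl acetate
Product: 20 [(2S,3R,4R)-2-(acetyloxy)-4-[(1R,3S)-3-(hydroxymethyl)-2,2-dimethylcyclopropyl]-3-[3-oxo-1-(tributylstannyl)prop-1-en-2-yl]-3,4-dihydro-2H-pyran-5-yl]methyl acetate
Conditions: TBAF/AcOH (1:1), THF, 0 °C → rt
Reagents that add atoms: none
Why: Acetic-acid-buffered fluoride desilylation frees the C-8 alcohol without cleaving the acetates, the vinylstannane or the enal, and no stereocentre is involved.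

Step 10
Reactants: 20 [(2S,3R,4R)-2-(acetyloxy)-4-[(1R,3S)-3-(hydroxymethyl)-2,2-dimethylcyclopropyl]-3-[3-oxo-1-(tributylstannyl)prop-1-en-2-yl]-3,4-dihydro-2H-pyran-5-yl]methyl acetate
Product: 21 [(2S,3R,4R)-2-(acetyloxy)-4-[(1R,3S)-3-formyl-2,2-dimethylcyclopropyl]-3-[3-oxo-1-(tributylstannyl)prop-1-en-2-yl]-3,4-dihydro-2H-pyran-5-yl]methyl acetate
Conditions: Dess–Martin periodinane, pyridine, CH2Cl2, 0 °C
Reagents that add atoms: none
Why: Buffered Dess–Martin oxidation gives the cis cyclopropanecarbaldehyde (the acyl-radical precursor) cold and without epimerising C-7, the stannane and enol ether being inert.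

Step 11
Reactants: 21 [(2S,3R,4R)-2-(acetyloxy)-4-[(1R,3S)-3-formyl-2,2-dimethylcyclopropyl]-3-[3-oxo-1-(tributylstannyl)prop-1-en-2-yl]-3,4-dihydro-2H-pyran-5-yl]methyl acetate
Product: 22 target CNP0263020.2, (1R,2S,5R,6R,7S)-2,15-diacetoxy-2,3-epoxy-8-oxo-2,3-secoaromadendra-3,9-dien-14-al
Conditions: tert-dodecanethiol (30 mol%), AIBN (20 mol%, portionwise), PhH (0.005 M), 80 °C
Reagents that add atoms: none
Why: Proposed new method: the thiyl radical abstracts the aldehydic hydrogen at C-8 (polarity-reversal catalysis), the σ-acyl radical (which neither decarbonylates nor opens the cyclopropane) adds 7-endo to the tin-bearing β-carbon C-9 of the enal rather than to the fully substituted C-10, and β-scission of the C–Sn bond gives the enone while Bu3Sn• regenerates the thiyl radical from the thiol, the closest known reactions being thiol-catalysed radical-chain hydroacylation of alkenes and radical addition–fragmentation on β-stannyl acrylates, and no stereocentre is formed or sits at a radical site.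

**Compound list**
1 | 3,3-dimethylcyclopropene | CC1(C)C=C1 | starting material
2 | vinylmagnesium bromide | C=C[Mg]Br | starting material
3 | formaldehyde (as paraformaldehyde) | C=O | starting material
4 | [(1S,3R)-3-ethenyl-2,2-dimethylcyclopropyl]methanol | C=C[C@@H]1[C@H](CO)C1(C)C | intermediate
5 | tert-butyl{[(1S,3R)-3-ethenyl-2,2-dimethylcyclopropyl]methoxy}diphenylsilane | C=C[C@@H]1[C@H](CO[Si](c2ccccc2)(c2ccccc2)C(C)(C)C)C1(C)C | intermediate
6 | (1R,3S)-3-({[tert-butyl(diphenyl)silyl]oxy}methyl)-2,2-dimethylcyclopropane-1-carbaldehyde | O=C[C@@H]1[C@H](CO[Si](c2ccccc2)(c2ccccc2)C(C)(C)C)C1(C)C | intermediate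
7 | tert-butyl{[(1S,3R)-3-(dimethoxymethyl)-2,2-dimethylcyclopropyl]methoxy}diphenylsilane | COC(OC)[C@@H]1[C@H](CO[Si](c2ccccc2)(c2ccccc2)C(C)(C)C)C1(C)C | intermediate
8 | (Z)-1-methoxybut-1-en-3-yne | CO/C=C\C#C | starting material
9 | tert-butyl({(1S,3R)-3-[2-ethynyl-1,3,3-trimethoxypropyl]-2,2-dimethylcyclopropyl}methoxy)diphenylsilane (mixture at the two new carbons) | COC(OC)C(C#C)C(OC)[C@@H]1[C@H](CO[Si](c2ccccc2)(c2ccccc2)C(C)(C)C)C1(C)C | intermediate
10 | (2E)-3-[(1R,3S)-3-({[tert-butyl(diphenyl)silyl]oxy}methyl)-2,2-dimethylcyclopropyl]-2-ethynylprop-2-enal | O=C/C(C#C)=C/[C@@H]1[C@H](CO[Si](c2ccccc2)(c2ccccc2)C(C)(C)C)C1(C)C | intermediate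
11 | sodium malonaldehyde (sodium (E)-3-oxoprop-1-en-1-olate) | [Na+].[O-]/C=C/C=O | starting material
12 | (4R)-4-[(1R,3S)-3-({[tert-butyl(diphenyl)silyl]oxy}methyl)-2,2-dimethylcyclopropyl]-3-ethynyl-2-hydroxy-3,4-dihydro-2H-pyran-5-carbaldehyde (mixture at C-2 and C-3 of the pyran) | O=CC1=COC(O)C(C#C)[C@H]1[C@@H]1[C@H](CO[Si](c2ccccc2)(c2ccccc2)C(C)(C)C)C1(C)C | intermediate
13 | (4R)-4-[(1R,3S)-3-({[tert-butyl(diphenyl)silyl]oxy}methyl)-2,2-dimethylcyclopropyl]-5-ethynyl-4H-pyran-3-carbaldehyde | O=CC1=COC=C(C#C)[C@H]1[C@@H]1[C@H](CO[Si](c2ccccc2)(c2ccccc2)C(C)(C)C)C1(C)C | intermediate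
14 | (2R,3R,4R)-4-[(1R,3S)-3-({[tert-butyl(diphenyl)silyl]oxy}methyl)-2,2-dimethylcyclopropyl]-2-chloro-3-ethynyl-3,4-dihydro-2H-pyran-5-carbaldehyde | O=CC1=CO[C@H](Cl)[C@@H](C#C)[C@H]1[C@@H]1[C@H](CO[Si](c2ccccc2)(c2ccccc2)C(C)(C)C)C1(C)C | intermediate
15 | (2S,3R,4R)-4-[(1R,3S)-3-({[tert-butyl(diphenyl)silyl]oxy}methyl)-2,2-dimethylcyclopropyl]-3-ethynyl-5-formyl-3,4-dihydro-2H-pyran-2-yl acetate | O=CC1=CO[C@@H](OC(C)=O)[C@@H](C#C)[C@H]1[C@@H]1[C@H](CO[Si](c2ccccc2)(c2ccccc2)C(C)(C)C)C1(C)C | intermediate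
16 | (2S,3R,4R)-4-[(1R,3S)-3-({[tert-butyl(diphenyl)silyl]oxy}methyl)-2,2-dimethylcyclopropyl]-3-ethynyl-5-(hydroxymethyl)-3,4-dihydro-2H-pyran-2-yl acetate | OCC1=CO[C@@H](OC(C)=O)[C@@H](C#C)[C@H]1[C@@H]1[C@H](CO[Si](c2ccccc2)(c2ccccc2)C(C)(C)C)C1(C)C | intermediate
17 | [(2S,3R,4R)-2-(acetyloxy)-4-[(1R,3S)-3-({[tert-butyl(diphenyl)silyl]oxy}methyl)-2,2-dimethylcyclopropyl]-3-ethynyl-3,4-dihydro-2H-pyran-5-yl]methyl acetate | CC(=O)OCC1=CO[C@@H](OC(C)=O)[C@@H](C#C)[C@H]1[C@@H]1[C@H](CO[Si](c2ccccc2)(c2ccccc2)C(C)(C)C)C1(C)C | intermediate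
18 | carbon monoxide | [C-]#[O+] | starting material
19 | [(2S,3R,4R)-2-(acetyloxy)-4-[(1R,3S)-3-({[tert-butyl(diphenyl)silyl]oxy}methyl)-2,2-dimethylcyclopropyl]-3-[3-oxo-1-(tributylstannyl)prop-1-en-2-yl]-3,4-dihydro-2H-pyran-5-yl]methyl acetate (E/Z mixture) | CC(=O)OCC1=CO[C@@H](OC(C)=O)[C@@H](C(C=O)=C[Sn](CCCC)(CCCC)CCCC)[C@H]1[C@@H]1[C@H](CO[Si](c2ccccc2)(c2ccccc2)C(C)(C)C)C1(C)C | intermediate
20 | [(2S,3R,4R)-2-(acetyloxy)-4-[(1R,3S)-3-(hydroxymethyl)-2,2-dimethylcyclopropyl]-3-[3-oxo-1-(tributylstannyl)prop-1-en-2-yl]-3,4-dihydro-2H-pyran-5-yl]methyl acetate | CC(=O)OCC1=CO[C@@H](OC(C)=O)[C@@H](C(C=O)=C[Sn](CCCC)(CCCC)CCCC)[C@H]1[C@@H]1[C@H](CO)C1(C)C | intermediate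
21 | [(2S,3R,4R)-2-(acetyloxy)-4-[(1R,3S)-3-formyl-2,2-dimethylcyclopropyl]-3-[3-oxo-1-(tributylstannyl)prop-1-en-2-yl]-3,4-dihydro-2H-pyran-5-yl]methyl acetate | CC(=O)OCC1=CO[C@@H](OC(C)=O)[C@@H](C(C=O)=C[Sn](CCCC)(CCCC)CCCC)[C@H]1[C@@H]1[C@H](C=O)C1(C)C | intermediate
22 | CNP0263020.2, (1R,2S,5R,6R,7S)-2,15-diacetoxy-2,3-epoxy-8-oxo-2,3-secoaromadendra-3,9-dien-14-al (H-1 and H-5 cis; acetoxy at C-2 cis to C-10 and C-6; cyclopropane on the face of H-1/H-5) | CC(=O)OCC1=CO[C@@H](OC(C)=O)[C@H]2C(C=O)=CC(=O)[C@H]3[C@@H]([C@@H]12)C3(C)C | target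

**Step count**
Total steps: 11. Longest linear sequence: 11 steps (1 → 22); compounds 2, 3, 8, 11 and 18 enter as purchased materials.

**Steps most likely to fail, with fallbacks**

Step 11 (radical ring closure). The acyl radical may be reduced or add intermolecularly before the 7-endo closure, and the released stannane can attack the product. The fallback sets out from 21 and returns at 22. Iododestannylation with iodine gives the β-iodo enal F4; only the isomer with iodine cis to C-1 can close, and the other is equilibrated under the same conditions. A Nozaki–Hiyama–Kishi cyclisation (CrCl2, NiCl2 catalytic, DMSO, high dilution) then joins C-9 to the C-8 aldehyde and gives the ring-closed C-8 carbinol F5 as an epimer mixture. Oxidation with MnO2 gives 22.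

Step 8 (radical stannylformylation). Direct hydrostannation and a 1,6-hydrogen shift from the CH2OSi group to the vinyl radical compete with CO capture. The fallback sets out from 17 and returns at 19. Silylformylation catalysed by Rh4(CO)12 with Me2PhSiH and CO (20 atm, PhH) places the formyl group on the internal alkyne carbon and gives the (Z)-β-silyl enal F2. Iododesilylation with N-iodosuccinimide in MeCN gives the (Z)-β-iodo enal F3. Stannylation with Bu3SnSnBu3 and Pd(PPh3)4 then gives 19 as a single alkene isomer.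

Step 6 (C-1 and C-2). The α-chloro ether may ionise, so that acetate enters from the less hindered face and gives the C-2 epimer. The fallback sets out from 13 and returns at 15. Hydration (PPTS, THF/H2O, 0 °C) protonates C-1 anti to the cyclopropyl group and gives the lactol F1, whose favoured anomer carries the axial hydroxyl trans to the ethynyl group. Mitsunobu esterification (PPh3, DIAD, AcOH, PhMe, −20 °C) inverts that anomer and gives 15.

Further compounds
F1 | step 6 | (2S,3R,4R)-4-[(1R,3S)-3-({[tert-butyl(diphenyl)silyl]oxy}methyl)-2,2-dimethylcyclopropyl]-3-ethynyl-2-hydroxy-3,4-dihydro-2H-pyran-5-carbaldehyde | O=CC1=CO[C@H](O)[C@@H](C#C)[C@H]1[C@@H]1[C@H](CO[Si](c2ccccc2)(c2ccccc2)C(C)(C)C)C1(C)C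
F2 | step 8 | [(2S,3R,4R)-2-(acetyloxy)-4-[(1R,3S)-3-({[tert-butyl(diphenyl)silyl]oxy}methyl)-2,2-dimethylcyclopropyl]-3-{(1Z)-1-[dimethyl(phenyl)silyl]-3-oxoprop-1-en-2-yl}-3,4-dihydro-2H-pyran-5-yl]methyl acetate | CC(=O)OCC1=CO[C@@H](OC(C)=O)[C@@H](/C(C=O)=C/[Si](C)(C)c2ccccc2)[C@H]1[C@@H]1[C@H](CO[Si](c2ccccc2)(c2ccccc2)C(C)(C)C)C1(C)C
F3 | step 8 | [(2S,3R,4R)-2-(acetyloxy)-4-[(1R,3S)-3-({[tert-butyl(diphenyl)silyl]oxy}methyl)-2,2-dimethylcyclopropyl]-3-[(1Z)-1-iodo-3-oxoprop-1-en-2-yl]-3,4-dihydro-2H-pyran-5-yl]methyl acetate | CC(=O)OCC1=CO[C@@H](OC(C)=O)[C@@H](/C(C=O)=C/I)[C@H]1[C@@H]1[C@H](CO[Si](c2ccccc2)(c2ccccc2)C(C)(C)C)C1(C)C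
F4 | step 11 | [(2S,3R,4R)-2-(acetyloxy)-4-[(1R,3S)-3-formyl-2,2-dimethylcyclopropyl]-3-[(1E)-1-iodo-3-oxoprop-1-en-2-yl]-3,4-dihydro-2H-pyran-5-yl]methyl acetate | CC(=O)OCC1=CO[C@@H](OC(C)=O)[C@@H](/C(C=O)=C\I)[C@H]1[C@@H]1[C@H](C=O)C1(C)C
F5 | step 11 | (1R,2S,5R,6R,7S)-2,15-diacetoxy-2,3-epoxy-8-hydroxy-2,3-secoaromadendra-3,9-dien-14-al (C-8 epimers) | CC(=O)OCC1=CO[C@@H](OC(C)=O)[C@H]2C(C=O)=CC(O)[C@H]3[C@@H]([C@@H]12)C3(C)C
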